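## Retrosynthetic overview

1. Rings are lettered A (3,5-dihydroxyphenyl end) to H (2,4,6-trihydroxyphenyl end). The plan rests on rings B, D and F. Each carries two adjacent aryloxy groups (C1–O toward A, C2–O toward H) set between C3–H and the C4–C6 triol, which is the footprint of a 3,4,5-trioxygenated benzyne that has taken up oxygen at C2 and a second group at C1.
2. Global O-demethylation leads back to the icosamethyl ether. Its four bonds A–O–C1(B), C–O–C1(D), E–O–C1(F) and G–O–C1(H) are cut as copper-catalysed couplings of unhindered phenols with doubly ortho-oxygenated aryl iodides.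
3. This reduces B–C, D–E and F–G to one two-ring module, with iodine on C1 of the pentaoxygenated ring and a benzyl ether on C4 of the other ring.
4. The module is cut at C2–O and C1–I into 3,4,5-trimethoxybenzyne (from a 2-iodoaryl 4-chlorobenzenesulfonate), the magnesium salt of 4-(benzyloxy)-2,6-dimethoxyphenol, and I2.
5. No ring is built, since all eight benzene rings are bought. They are joined in the order B–C module, then A, then D–E, then F–G, then H.

Key step: step 5

Remark on the chemistry: the target has no stereocentre, and its diaryl ether axes are assumed to rotate freely, so no stereodescriptor is needed.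

Numbering used below:
- In rings B, D and F, C1 bears the oxygen toward A, C2 bears the oxygen toward H, C3 is CH, and C4–C6 bear oxygen.
- In rings C, E and G, C1 is bonded to the oxygen on C2 of the preceding ring, C2 and C6 bear oxygen, and C4 bears the oxygen leading to C1 of the next ring.

## Route

Step 1
Reactants: 1 3,4,5-trimethoxyphenol
Product: 2 2-iodo-3,4,5-trimethoxyphenol
Conditions: NIS (1.0 equiv), MeCN, 0 °C, dark
Reagents that add atoms: N-iodosuccinimide, O=C1CCC(=O)N1I
Why: Electrophilic aromatic iodination; the free hydroxyl directs NIS to one of two equivalent ortho positions (the para position carries a methoxy group), and one equivalent at low temperature should hold back di-iodination.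

Step 2
Reactants: 2 2-iodo-3,4,5-trimethoxyphenol
Product: 3 2-iodo-3,4,5-trimethoxyphenyl 4-chlorobenzenesulfonate
Conditions: 4-ClC6H4SO2Cl, Et3N, DMAP (cat.), CH2Cl2, 0 °C → rt
Reagents that add atoms: 4-chlorobenzenesulfonyl chloride, O=S(=O)(Cl)c1ccc(Cl)cc1
Why: Routine O-sulfonylation of a phenol; this sulfonate tolerates iodine–magnesium exchange at −78 °C and leaves readily on warming.

Step 3
Reactants: 4 2,6-dimethoxy-1,4-benzoquinone
Product: 5 2,6-dimethoxybenzene-1,4-diol
Conditions: Na2S2O4, THF/H2O, rt, argon
Reagents that add atoms: none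
Why: Dithionite reduction of a para-quinone to its hydroquinone is fast and touches nothing else in the molecule.

Step 4
Reactants: 5 2,6-dimethoxybenzene-1,4-diol
Product: 6 4-(benzyloxy)-2,6-dimethoxyphenol
Conditions: BnBr (1.0 equiv), K2CO3 (1.1 equiv), DMF, rt, argon
Reagents that add atoms: benzyl bromide, BrCc1ccccc1
Why: Williamson ether synthesis; the C4 hydroxyl is both the more acidic one (meta to two methoxy groups) and the uncrowded one, whereas the C1 hydroxyl is flanked and hydrogen-bonded by two methoxy groups, so a weak base and one equivalent of halide should alkylate C4–OH.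

Step 5
Reactants: 3 2-iodo-3,4,5-trimethoxyphenyl 4-chlorobenzenesulfonate; 6 4-(benzyloxy)-2,6-dimethoxyphenol
Product: 11 5-(benzyloxy)-2-(2-iodo-3,4,5-trimethoxyphenoxy)-1,3-dimethoxybenzene, via magnesium phenoxide 7 (not isolated), via magnesiated sulfonate 8 (not isolated), via 3,4,5-trimethoxybenzyne 9 (not isolated), via adduct arylmagnesium chloride 10 (not isolated)
Conditions: 6 (2.0 equiv), iPrMgCl·LiCl (2.0 equiv), THF, 0 °C; 3 (1.0 equiv), then iPrMgCl·LiCl (1.05 equiv), −78 °C, 1 h; −78 → 0 °C; I2 (1.2 equiv) in THF, −78 °C → rt; aq. Na2S2O3/NH4Cl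
Reagents that add atoms: iodine, II; isopropylmagnesium chloride–lithium chloride, CC(C)[Mg]Cl.[Li+].[Cl-] (supplies the Mg and Cl of 7, 8 and 10 only)
Why: Proposed new method: iodine–magnesium exchange on 3 gives 8, which on warming expels magnesium 4-chlorobenzenesulfonate to release aryne 9; the oxygen of 7 adds to the carbon that carried the sulfonate (ring B C2), the charge that develops at C1 is held as arylmagnesium 10, and I2 turns it into the C1–I bond in the same flask. The closest known reactions are the addition of magnesium thiolates, selenides and amides to arynes released from 2-magnesiated aryl sulfonates with electrophilic trapping of the new arylmagnesium, and the plain O-arylation of phenols by arynes that ends in protonation; an aryloxide has not been carried through the three-component version. The step needs regioselectivity, and the C6 methoxy group next to the triple bond should secure it, because its inductive pull and the resulting distortion of the aryne make the remote carbon C2 the electrophilic one and place the carbanion at C1, where the same oxygen can chelate magnesium. O-arylation rather than C-arylation follows from the substrate, since both ortho positions and the para position of 7 are substituted. Protonation of 10 is avoided because every acidic proton is removed before the aryne is released, and the excess of 7 is meant to outrun addition of 8 or of residual iPrMgCl to 9. No ring is closed and no stereocentre is formed.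

Step 6
Reactants: 11 5-(benzyloxy)-2-(2-iodo-3,4,5-trimethoxyphenoxy)-1,3-dimethoxybenzene; 12 3,5-dimethoxyphenol
Product: 13 1-[4-(benzyloxy)-2,6-dimethoxyphenoxy]-2-(3,5-dimethoxyphenoxy)-3,4,5-trimethoxybenzene (trimer benzyl ether A–C)
Conditions: CuI (10 mol %), picolinic acid (20 mol %), K3PO4 (2 equiv), DMSO, 90 °C, argon
Reagents that add atoms: none
Why: Ullmann-type diaryl ether synthesis; the CuI/picolinic acid system is established for di-ortho-substituted aryl iodides, the phenol has two free ortho positions, and benzyl and methyl ethers are inert to K3PO4.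

Step 7
Reactants: 13 trimer benzyl ether A–C
Product: 14 4-[2-(3,5-dimethoxyphenoxy)-3,4,5-trimethoxyphenoxy]-3,5-dimethoxyphenol (trimer phenol A–C)
Conditions: H2 (1 atm), 10% Pd/C, EtOAc/MeOH, rt
Reagents that add atoms: none
Why: Catalytic hydrogenolysis cleaves only the benzylic C–O bond; aryl methyl ethers and diaryl ethers are untouched, and no aryl halide is left in the molecule.

Step 8
Reactants: 14 trimer phenol A–C; 11 module iodide
Product: 15 pentamer benzyl ether A–E (twelve OMe; OBn on C4 of ring E)
Conditions: 11 (1.3 equiv), CuI (20 mol %), picolinic acid (40 mol %), K3PO4 (2 equiv), DMSO, 95 °C, argon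
Reagents that add atoms: none
Why: Ullmann-type diaryl ether synthesis as in step 6; the nucleophile is the uncrowded C4 hydroxyl of ring C (two ortho hydrogens), so the steric load lies only on the iodide, for which the ligand system is suited.

Step 9
Reactants: 15 pentamer benzyl ether A–E
Product: 16 pentamer phenol A–E (twelve OMe; OH on C4 of ring E)
Conditions: H2 (1 atm), 10% Pd/C, THF/MeOH, rt
Reagents that add atoms: none
Why: Catalytic hydrogenolysis of the single benzyl ether, with all other C–O bonds inert as in step 7.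

Step 10
Reactants: 16 pentamer phenol A–E; 11 module iodide
Product: 17 heptamer benzyl ether A–G (seventeen OMe; OBn on C4 of ring G)
Conditions: 11 (1.5 equiv), CuI (20 mol %), picolinic acid (40 mol %), K3PO4 (2 equiv), DMSO, 95 °C, argon
Reagents that add atoms: none
Why: Third use of the same Ullmann-type coupling; the reacting sites are locally identical to those of step 8, so the same reactivity is expected.

Step 11
Reactants: 17 heptamer benzyl ether A–G
Product: 18 heptamer phenol A–G (seventeen OMe; OH on C4 of ring G)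
Conditions: H2 (1 atm), 10% Pd/C, THF/MeOH, rt
Reagents that add atoms: none
Why: Catalytic hydrogenolysis of the single benzyl ether as in steps 7 and 9.

Step 12
Reactants: 18 heptamer phenol A–G; 19 2-iodo-1,3,5-trimethoxybenzene
Product: 20 icosamethyl ether of the target (octamer A–H)
Conditions: 19 (3 equiv), CuI (20 mol %), picolinic acid (40 mol %), K3PO4 (2 equiv), DMSO, 95 °C, argon
Reagents that add atoms: none
Why: Ullmann-type diaryl ether synthesis with a cheap 2,6-dimethoxyaryl iodide that can be used in excess to drive the conversion of the valuable phenol.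

Step 13
Reactants: 20 icosamethyl ether of the target
Product: 21 target CNP0319661.0
Conditions: BBr3 (60 equiv), CH2Cl2, −78 °C → rt, argon; H2O, 0 °C; co-evaporation with MeOH; Sephadex LH-20 with degassed aq. MeOH
Reagents that add atoms: none
Why: Lewis-acid cleavage of aryl methyl ethers with BBr3 breaks only the O–CH3 bonds, is assisted by chelation in the vicinal trimethoxy arrays, and leaves the seven diaryl ether bonds intact.

## Compound list

1 | 3,4,5-trimethoxyphenol | COc1cc(O)cc(OC)c1OC | starting material
2 | 2-iodo-3,4,5-trimethoxyphenol | COc1cc(O)c(I)c(OC)c1OC | intermediate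
3 | 2-iodo-3,4,5-trimethoxyphenyl 4-chlorobenzenesulfonate | COc1cc(OS(=O)(=O)c2ccc(Cl)cc2)c(I)c(OC)c1OC | intermediate
4 | 2,6-dimethoxy-1,4-benzoquinone | COC1=CC(=O)C=C(OC)C1=O | starting material
5 | 2,6-dimethoxybenzene-1,4-diol | COc1cc(O)cc(OC)c1O | intermediate
6 | 4-(benzyloxy)-2,6-dimethoxyphenol | COc1cc(OCc2ccccc2)cc(OC)c1O | intermediate
7 | chloromagnesium 4-(benzyloxy)-2,6-dimethoxyphenoxide | COc1cc(OCc2ccccc2)cc(OC)c1O[Mg]Cl | intermediate
8 | 2-(chloromagnesio)-3,4,5-trimethoxyphenyl 4-chlorobenzenesulfonate | COc1cc(OS(=O)(=O)c2ccc(Cl)cc2)c([Mg]Cl)c(OC)c1OC | intermediate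
9 | 3,4,5-trimethoxybenzyne | COC1=CC#CC(OC)=C1OC | intermediate
10 | {2-[4-(benzyloxy)-2,6-dimethoxyphenoxy]-4,5,6-trimethoxyphenyl}magnesium chloride | COc1cc(OCc2ccccc2)cc(OC)c1Oc1cc(OC)c(OC)c(OC)c1[Mg]Cl | intermediate
11 | 5-(benzyloxy)-2-(2-iodo-3,4,5-trimethoxyphenoxy)-1,3-dimethoxybenzene (module iodide) | COc1cc(OCc2ccccc2)cc(OC)c1Oc1cc(OC)c(OC)c(OC)c1I | intermediate
12 | 3,5-dimethoxyphenol | COc1cc(O)cc(OC)c1 | starting material
13 | 1-[4-(benzyloxy)-2,6-dimethoxyphenoxy]-2-(3,5-dimethoxyphenoxy)-3,4,5-trimethoxybenzene (trimer benzyl ether A–C) | COc1cc(OC)cc(Oc2c(Oc3c(OC)cc(OCc4ccccc4)cc3OC)cc(OC)c(OC)c2OC)c1 | intermediate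
14 | 4-[2-(3,5-dimethoxyphenoxy)-3,4,5-trimethoxyphenoxy]-3,5-dimethoxyphenol (trimer phenol A–C) | COc1cc(OC)cc(Oc2c(Oc3c(OC)cc(O)cc3OC)cc(OC)c(OC)c2OC)c1 | intermediate
15 | pentamer benzyl ether A–E (oxygen on C4 of ring C bonded to C1 of ring D; OBn on C4 of ring E) | COc1cc(OC)cc(Oc2c(Oc3c(OC)cc(Oc4c(Oc5c(OC)cc(OCc6ccccc6)cc5OC)cc(OC)c(OC)c4OC)cc3OC)cc(OC)c(OC)c2OC)c1 | intermediate
16 | pentamer phenol A–E (OH on C4 of ring E) | COc1cc(OC)cc(Oc2c(Oc3c(OC)cc(Oc4c(Oc5c(OC)cc(O)cc5OC)cc(OC)c(OC)c4OC)cc3OC)cc(OC)c(OC)c2OC)c1 | intermediate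
17 | heptamer benzyl ether A–G (oxygen on C4 of ring E bonded to C1 of ring F; OBn on C4 of ring G) | COc1cc(OC)cc(Oc2c(Oc3c(OC)cc(Oc4c(Oc5c(OC)cc(Oc6c(Oc7c(OC)cc(OCc8ccccc8)cc7OC)cc(OC)c(OC)c6OC)cc5OC)cc(OC)c(OC)c4OC)cc3OC)cc(OC)c(OC)c2OC)c1 | intermediate
18 | heptamer phenol A–G (OH on C4 of ring G) | COc1cc(OC)cc(Oc2c(Oc3c(OC)cc(Oc4c(Oc5c(OC)cc(Oc6c(Oc7c(OC)cc(O)cc7OC)cc(OC)c(OC)c6OC)cc5OC)cc(OC)c(OC)c4OC)cc3OC)cc(OC)c(OC)c2OC)c1 | intermediate
19 | 2-iodo-1,3,5-trimethoxybenzene | COc1cc(OC)c(I)c(OC)c1 | starting material
20 | icosamethyl ether of the target (octamer A–H) | COc1cc(OC)cc(Oc2c(Oc3c(OC)cc(Oc4c(Oc5c(OC)cc(Oc6c(Oc7c(OC)cc(Oc8c(OC)cc(OC)cc8OC)cc7OC)cc(OC)c(OC)c6OC)cc5OC)cc(OC)c(OC)c4OC)cc3OC)cc(OC)c(OC)c2OC)c1 | intermediate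
21 | CNP0319661.0 (octameric phlorethol-type polyphenol A–H) | Oc1cc(O)cc(Oc2c(Oc3c(O)cc(Oc4c(Oc5c(O)cc(Oc6c(Oc7c(O)cc(Oc8c(O)cc(O)cc8O)cc7O)cc(O)c(O)c6O)cc5O)cc(O)c(O)c4O)cc3O)cc(O)c(O)c2O)c1 | target

## Step count and risks

Total step count: 13.
Longest linear sequence: 11 steps (1 → 2 → 3 → 11 → 13 → 14 → 15 → 16 → 17 → 18 → 20 → 21). Steps 3 and 4 form the side branch to 6.

**Risk 1, step 5 (new method).**
- What may go wrong: the magnesium aryloxide may add too slowly, so that the aryne is lost to attack by the magnesiated sulfonate or by the isopropyl Grignard reagent. The adduct may be protonated before iodine arrives, and iodine may oxidise surplus phenoxide.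
- Constraint on the fallback: direct iodination of a halogen-free B–C diaryl ether is not an option, because ring C is at least as nucleophilic as ring B. The fallback therefore installs the halogen beforehand.
- Fallback by known chemistry, setting out from 6 and coming back at 11: commercial 5-iodo-1,2,3-trimethoxybenzene F1 is brominated with NBS in MeCN at one of its two equivalent free positions, giving 2-bromo-1-iodo-3,4,5-trimethoxybenzene F2. A chemoselective Ullmann ether synthesis (CuI, N,N-dimethylglycine, Cs2CO3, 1,4-dioxane, 90 °C) joins 6 to the more reactive and less crowded C–I carbon. This should give 5-(benzyloxy)-2-(2-bromo-3,4,5-trimethoxyphenoxy)-1,3-dimethoxybenzene F3. Bromine–lithium exchange (nBuLi, THF, −78 °C) gives the aryllithium F4, which I2 converts into 11.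

**Risk 2, step 10.**
- What may go wrong: slow engagement of the doubly ortho-oxygenated iodide by copper lets hydrodeiodination of the module and thermal decay of the large phenoxide compete. Separating the product from unreacted oligomers also becomes harder as the chain grows.
- Fallback with reversed polarity of the union, setting out from 11 and 16 and coming back at 17: 11 is re-magnesiated with iPrMgCl·LiCl (THF, −20 °C) to 10. This is borylated with B(OMe)3 to the dimethyl arylboronate F5 and oxidised with H2O2/NaOH at 0 °C to 6-[4-(benzyloxy)-2,6-dimethoxyphenoxy]-2,3,4-trimethoxyphenol F6. Separately, 16 is converted with Tf2O/pyridine (CH2Cl2, 0 °C) into the pentamer triflate F7, whose reacting carbon has two free ortho positions. A palladium-catalysed C–O coupling of Buchwald–Hartwig type (Pd(OAc)2, tBuXPhos, K3PO4, toluene, 100 °C) of F7 with F6 should give 17. The same reversal could serve steps 6 and 8.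

**Risk 3, step 13.**
- What may go wrong: precipitation of partly cleaved boron aryloxides may stop the reaction short of twenty cleavages, and the free pentaoxygenated rings may be oxidised by air during chromatography.
- Fallback by capture and release, setting out from 20 and coming back at 21: the crude BBr3 product is not purified but acetylated at once (Ac2O, pyridine, DMAP, rt) to the icosaacetate F8. This is a neutral and air-stable compound that can be chromatographed on silica gel and freed from congeners that still carry methyl groups, which go back to BBr3. Acid-catalysed transesterification (catalytic HCl in MeOH, argon, rt → 40 °C) then releases 21 beside a volatile ester only, so the free polyphenol needs no chromatography.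

## Further compounds

F1 | step 5 | 5-iodo-1,2,3-trimethoxybenzene (commercial) | COc1cc(I)cc(OC)c1OC
F2 | step 5 | 2-bromo-1-iodo-3,4,5-trimethoxybenzene | COc1cc(I)c(Br)c(OC)c1OC
F3 | step 5 | 5-(benzyloxy)-2-(2-bromo-3,4,5-trimethoxyphenoxy)-1,3-dimethoxybenzene | COc1cc(OCc2ccccc2)cc(OC)c1Oc1cc(OC)c(OC)c(OC)c1Br
F4 | step 5 | {2-[4-(benzyloxy)-2,6-dimethoxyphenoxy]-4,5,6-trimethoxyphenyl}lithium | COc1cc(OCc2ccccc2)cc(OC)c1Oc1cc(OC)c(OC)c(OC)c1[Li]
F5 | step 10 | dimethyl {2-[4-(benzyloxy)-2,6-dimethoxyphenoxy]-4,5,6-trimethoxyphenyl}boronate | COc1cc(OCc2ccccc2)cc(OC)c1Oc1cc(OC)c(OC)c(OC)c1B(OC)OC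
F6 | step 10 | 6-[4-(benzyloxy)-2,6-dimethoxyphenoxy]-2,3,4-trimethoxyphenol | COc1cc(OCc2ccccc2)cc(OC)c1Oc1cc(OC)c(OC)c(OC)c1O
F7 | step 10 | pentamer triflate A–E (OTf on C4 of ring E) | COc1cc(OC)cc(Oc2c(Oc3c(OC)cc(Oc4c(Oc5c(OC)cc(OS(=O)(=O)C(F)(F)F)cc5OC)cc(OC)c(OC)c4OC)cc3OC)cc(OC)c(OC)c2OC)c1
F8 | step 13 | icosaacetate of the target | CC(=O)Oc1cc(OC(C)=O)cc(Oc2c(Oc3c(OC(C)=O)cc(Oc4c(Oc5c(OC(C)=O)cc(Oc6c(Oc7c(OC(C)=O)cc(Oc8c(OC(C)=O)cc(OC(C)=O)cc8OC(C)=O)cc7OC(C)=O)cc(OC(C)=O)c(OC(C)=O)c6OC(C)=O)cc5OC(C)=O)cc(OC(C)=O)c(OC(C)=O)c4OC(C)=O)cc3OC(C)=O)cc(OC(C)=O)c(OC(C)=O)c2OC(C)=O)c1
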